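Ring B is not brought in as a gallate but grown on the finished chromone: the C1'–C6' and C2'–C3' bonds are made last. A 4-chloro-2,3-bis(benzyloxy)cyclobutenone is joined at its C4 to the α-carbon of a 2-(1-stannylvinyl)chromone (rings A and C), and the resulting 4-alkenylcyclobutenone rearranges thermally to a phenol. The step exploits the three adjacent oxygens on C3', C4' and C5' of ring B, of which only O-3' must be sulfated: the cyclobutenone carbonyl carbon emerges as C3' with a free hydroxyl, whereas the two enol-ether carbons emerge as benzyl-protected C4' and C5'. O-7 is carried as a silyl ether and O-5 as a benzyl ether.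

Key step: step 9

Remark on the chemistry: sulfate monoesters are written as free hydrogen sulfates, as in the target structure; in the flask they would be trialkylammonium salts, and the target would be set free at the very end by brief contact with a cold acidic ion-exchange resin.

Step 1
Reactants: 1 squaric acid; 2 benzyl alcohol
Product: 3 dibenzyl squarate [3,4-bis(benzyloxy)cyclobut-3-ene-1,2-dione]
Conditions: BnOH (5 equiv in all), toluene, reflux, Dean–Stark trap
Reagents that add atoms: benzyl alcohol (second equivalent), OCc1ccccc1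
Why: Twofold Fischer-type esterification, one molecule of benzyl alcohol per acidic hydroxyl, with azeotropic removal of water is the standard route to dialkyl squarates and should work because squaric acid is a strong vinylogous diacid that catalyses its own esterification.

Step 2
Reactants: 3 dibenzyl squarate
Product: 4 2,3-bis(benzyloxy)-4-hydroxycyclobut-2-en-1-one (racemic)
Conditions: LiAlH(OtBu)3 (1.05 equiv), THF, −78 → −20 °C; aq. KNaC4H4O6, 0 °C
Reagents that add atoms: none
Why: Chemoselective 1,2-reduction of one of the two equivalent vinylogous-ester carbonyls by a bulky aluminium hydride should stop at the mono-alcohol, as is known for other dialkyl squarates; the new stereocentre is formed without control (racemate) and disappears in step 9.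

Step 3
Reactants: 4 2,3-bis(benzyloxy)-4-hydroxycyclobut-2-en-1-one
Product: 6 2,3-bis(benzyloxy)-4-chlorocyclobut-2-en-1-one (racemic), via cyclobutenyl mesylate 5 (not isolated)
Conditions: MsCl, Et3N, CH2Cl2, −40 → 0 °C; cold aqueous wash, solution dried and used at once
Reagents that add atoms: methanesulfonyl chloride, CS(=O)(=O)Cl
Why: Conversion of an allylic alcohol into the chloride through its sulfonate ester, with the chloride ion of Et3N·HCl displacing the mesylate, should place chlorine at C4 because only this position restores the vinylogous ester, and the anhydrous, acid-free medium avoids the known acid-induced collapse of such alcohols to cyclobutenediones; C4 stays racemic.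

Step 4
Reactants: 7 2,4,6-trihydroxyacetophenone
Product: 8 1-[2,6-dihydroxy-4-(triisopropylsilyloxy)phenyl]ethan-1-one
Conditions: TIPSCl (1.05 equiv), imidazole, DMF, 0 °C
Reagents that add atoms: chlorotriisopropylsilane, CC(C)[Si](Cl)(C(C)C)C(C)C
Why: Regioselective phenol silylation should take place at the hydroxyl para to the acetyl group, the only one that is neither hydrogen-bonded to the carbonyl nor flanked by the acetyl group, and the bulk of the silyl chloride sharpens this preference.

Step 5
Reactants: 8 1-[2,6-dihydroxy-4-(triisopropylsilyloxy)phenyl]ethan-1-one; 2 benzyl alcohol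
Product: 9 1-[2-(benzyloxy)-6-hydroxy-4-(triisopropylsilyloxy)phenyl]ethan-1-one
Conditions: BnOH (1.1 equiv), PPh3, DIAD, THF, 0 °C → rt
Reagents that add atoms: none
Why: Mitsunobu etherification under neutral conditions leaves the aryl silyl ether in place and should stop after one benzylation, because the remaining hydroxyl is then locked in a strong hydrogen bond to the ketone.

Step 6
Reactants: 9 1-[2-(benzyloxy)-6-hydroxy-4-(triisopropylsilyloxy)phenyl]ethan-1-one; 10 ethyl 2,2-diethoxypropanoate
Product: 12 2-acetyl-5-(benzyloxy)-7-(triisopropylsilyloxy)-4H-chromen-4-one, via ketal diketone 11 (not isolated)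
Conditions: LiN(SiMe3)2 (3.3 equiv), THF, −78 → 0 °C; then 3 M aq. HCl, 55 °C
Reagents that add atoms: water, O
Why: Crossed Claisen condensation of the lithium dianion (phenoxide plus enolate) with a non-enolisable α,α-dialkoxy ester, followed in the same flask by acid-mediated cyclodehydration of the o-hydroxyaryl 1,3-diketone and hydrolysis of the ketal (the acetyl oxygen then comes from water), is the established chromone synthesis from o-hydroxyacetophenones and activated esters, and lithium amide bases are known to spare aryl silyl ethers in such acylations.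

Step 7
Reactants: 12 2-acetyl-5-(benzyloxy)-7-(triisopropylsilyloxy)-4H-chromen-4-one
Product: 13 1-[5-(benzyloxy)-4-oxo-7-(triisopropylsilyloxy)-4H-chromen-2-yl]vinyl trifluoromethanesulfonate
Conditions: KN(SiMe3)2 (1.1 equiv), THF, −78 °C; then PhNTf2, −78 → 0 °C
Reagents that add atoms: N-phenylbis(trifluoromethanesulfonimide), O=S(=O)(N(c1ccccc1)S(=O)(=O)C(F)(F)F)C(F)(F)F
Why: Kinetic deprotonation of the acetyl methyl group, the only enolisable position, and O-sulfonylation of the potassium enolate (enol triflate formation) should give the terminal vinyl triflate.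

Step 8
Reactants: 13 1-[5-(benzyloxy)-4-oxo-7-(triisopropylsilyloxy)-4H-chromen-2-yl]vinyl trifluoromethanesulfonate
Product: 14 5-(benzyloxy)-7-(triisopropylsilyloxy)-2-[1-(trimethylstannyl)vinyl]-4H-chromen-4-one
Conditions: Me3SnSnMe3 (1.5 equiv), Pd(PPh3)4 (5 mol %), LiCl (6 equiv), THF, 60 °C
Reagents that add atoms: hexamethylditin, C[Sn](C)(C)[Sn](C)(C)C
Why: Palladium-catalysed stannylation of a vinyl triflate with a distannane (oxidative addition to zerovalent palladium, tin–tin transmetalation, reductive elimination, LiCl keeping the vinylpalladium intermediate alive) is a standard route to 1-substituted vinylstannanes.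

Step 9
Reactants: 6 2,3-bis(benzyloxy)-4-chlorocyclobut-2-en-1-one; 14 5-(benzyloxy)-7-(triisopropylsilyloxy)-2-[1-(trimethylstannyl)vinyl]-4H-chromen-4-one
Product: 18 5-(benzyloxy)-2-[3,4-bis(benzyloxy)-5-hydroxyphenyl]-7-(triisopropylsilyloxy)-4H-chromen-4-one, via coupled 4-alkenylcyclobutenone 15 (not isolated), via dienylketene 16 (not isolated), via cyclohexadienone 17 (not isolated)
Conditions: 6 (1.3 equiv), PdCl2(PhCN)2 (5 mol %), tri(2-furyl)phosphine (10 mol %), dioxane, 50 °C; then 100 °C
Reagents that add atoms: none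
Why: Zerovalent palladium, formed from PdCl2(PhCN)2 and the stannane, inserts into the allylic C4–Cl bond of 6, the 1-(chromon-2-yl)vinyl group passes from tin to palladium, and reductive elimination at C4 gives 15 (C1'–C6'); this is the Stille coupling established for 4-chlorocyclobutenones and alkenylstannanes, here applied to a 2,3-dialkoxy member. At 100 °C 15 undergoes thermal conrotatory four-electron opening of its C1–C4 bond to dienylketene 16, and ring B is closed by disrotatory six-electron electrocyclisation between the ketene carbon and the vinyl CH2 (C2'–C3') to give 17, which tautomerises to phenol 18. No stereocentre is formed, since C4 of racemic 6 ends as the aromatic C6'–H. The coupling must occur at C4 and not at C2, which the substrate secures because C4 is the unsubstituted allyl terminus and only bond formation there keeps the vinylogous ester conjugation. The alkenyl group must rotate inward, which is secured by the reversibility of the ring opening: the outward ketene can only reclose to 15, whereas the inward ketene is drained irreversibly into the aromatic ring. The ketene carbon thus becomes C3' with the only free hydroxyl of ring B, the benzyloxy carbons become C4' and C5', and non-polar dioxane is chosen to suppress ionisation of the labile chloride.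

Step 10
Reactants: 18 5-(benzyloxy)-2-[3,4-bis(benzyloxy)-5-hydroxyphenyl]-7-(triisopropylsilyloxy)-4H-chromen-4-one
Product: 19 5-(benzyloxy)-2-[3,4-bis(benzyloxy)-5-hydroxyphenyl]-7-hydroxy-4H-chromen-4-one
Conditions: Bu4NF (1.1 equiv), AcOH (1.2 equiv), THF, 0 °C
Reagents that add atoms: none
Why: Fluoride-induced cleavage of the aryl silyl ether, buffered with acetic acid so that the phenols are not exposed to base, should free O-7 and leave the three benzyl ethers untouched.

Step 11
Reactants: 19 5-(benzyloxy)-2-[3,4-bis(benzyloxy)-5-hydroxyphenyl]-7-hydroxy-4H-chromen-4-one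
Product: 20 5-(benzyloxy)-2-[3,4-bis(benzyloxy)-5-(sulfooxy)phenyl]-4-oxo-4H-chromen-7-yl hydrogen sulfate
Conditions: SO3·NMe3 (8 equiv), Et3N, DMF, 60 °C
Reagents that add atoms: sulfur trioxide–trimethylamine complex, C[N+](C)(C)S(=O)(=O)[O-]
Why: O-Sulfation of phenols with a sulfur trioxide–amine complex should sulfate O-7 and O-3', the only free hydroxyls, since every other oxygen is a benzyl ether.

Step 12
Reactants: 20 5-(benzyloxy)-2-[3,4-bis(benzyloxy)-5-(sulfooxy)phenyl]-4-oxo-4H-chromen-7-yl hydrogen sulfate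
Product: 21 tricetin 7,3'-disulfate
Conditions: H2 (1 atm), palladium on carbon (Pd/C, 10%), MeOH–THF, rt; then acidic cation-exchange resin, 0 °C, freeze-drying
Reagents that add atoms: none
Why: Hydrogenolysis of the three benzyl aryl ethers over palladium is compatible with aryl sulfate monoesters and, at atmospheric pressure with monitoring, with the C2=C3 double bond of the flavone.

Compound list
1 | squaric acid | O=c1c(O)c(O)c1=O | starting material
2 | benzyl alcohol | OCc1ccccc1 | starting material
3 | dibenzyl squarate [3,4-bis(benzyloxy)cyclobut-3-ene-1,2-dione] | O=C1C(=O)C(OCc2ccccc2)=C1OCc1ccccc1 | intermediate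
4 | 2,3-bis(benzyloxy)-4-hydroxycyclobut-2-en-1-one (racemic) | O=C1C(OCc2ccccc2)=C(OCc2ccccc2)C1O | intermediate
5 | 2,3-bis(benzyloxy)-4-oxocyclobut-2-en-1-yl methanesulfonate (racemic) | CS(=O)(=O)OC1C(=O)C(OCc2ccccc2)=C1OCc1ccccc1 | intermediate
6 | 2,3-bis(benzyloxy)-4-chlorocyclobut-2-en-1-one (racemic) | O=C1C(OCc2ccccc2)=C(OCc2ccccc2)C1Cl | intermediate
7 | 2,4,6-trihydroxyacetophenone | CC(=O)c1c(O)cc(O)cc1O | starting material
8 | 1-[2,6-dihydroxy-4-(triisopropylsilyloxy)phenyl]ethan-1-one | CC(=O)c1c(O)cc(O[Si](C(C)C)(C(C)C)C(C)C)cc1O | intermediate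
9 | 1-[2-(benzyloxy)-6-hydroxy-4-(triisopropylsilyloxy)phenyl]ethan-1-one | CC(=O)c1c(O)cc(O[Si](C(C)C)(C(C)C)C(C)C)cc1OCc1ccccc1 | intermediate
10 | ethyl 2,2-diethoxypropanoate | CCOC(=O)C(C)(OCC)OCC | starting material
11 | 1-[2-(benzyloxy)-6-hydroxy-4-(triisopropylsilyloxy)phenyl]-4,4-diethoxypentane-1,3-dione | CCOC(C)(OCC)C(=O)CC(=O)c1c(O)cc(O[Si](C(C)C)(C(C)C)C(C)C)cc1OCc1ccccc1 | intermediate
12 | 2-acetyl-5-(benzyloxy)-7-(triisopropylsilyloxy)-4H-chromen-4-one | CC(=O)c1cc(=O)c2c(OCc3ccccc3)cc(O[Si](C(C)C)(C(C)C)C(C)C)cc2o1 | intermediate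
13 | 1-[5-(benzyloxy)-4-oxo-7-(triisopropylsilyloxy)-4H-chromen-2-yl]vinyl trifluoromethanesulfonate | C=C(OS(=O)(=O)C(F)(F)F)c1cc(=O)c2c(OCc3ccccc3)cc(O[Si](C(C)C)(C(C)C)C(C)C)cc2o1 | intermediate
14 | 5-(benzyloxy)-7-(triisopropylsilyloxy)-2-[1-(trimethylstannyl)vinyl]-4H-chromen-4-one | C=C([Sn](C)(C)C)c1cc(=O)c2c(OCc3ccccc3)cc(O[Si](C(C)C)(C(C)C)C(C)C)cc2o1 | intermediate
15 | 2,3-bis(benzyloxy)-4-{1-[5-(benzyloxy)-4-oxo-7-(triisopropylsilyloxy)-4H-chromen-2-yl]vinyl}cyclobut-2-en-1-one (racemic) | O=C1C(OCc2ccccc2)=C(OCc2ccccc2)C1C(=C)c1cc(=O)c2c(OCc3ccccc3)cc(O[Si](C(C)C)(C(C)C)C(C)C)cc2o1 | intermediate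
16 | 2,3-bis(benzyloxy)-5-[5-(benzyloxy)-4-oxo-7-(triisopropylsilyloxy)-4H-chromen-2-yl]hexa-1,3,5-trien-1-one, ketene carbon chain and alkenyl group cis across C3=C4 | O=C=C(OCc1ccccc1)/C(OCc1ccccc1)=C\C(=C)c1cc(=O)c2c(OCc3ccccc3)cc(O[Si](C(C)C)(C(C)C)C(C)C)cc2o1 | intermediate
17 | 2-[3,4-bis(benzyloxy)-5-oxocyclohexa-1,3-dien-1-yl]-5-(benzyloxy)-7-(triisopropylsilyloxy)-4H-chromen-4-one (keto tautomer of 18, CH2 between the carbonyl and the chromonyl-bearing carbon) | O=C1CC(c2cc(=O)c3c(OCc4ccccc4)cc(O[Si](C(C)C)(C(C)C)C(C)C)cc3o2)=CC(OCc2ccccc2)=C1OCc1ccccc1 | intermediate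
18 | 5-(benzyloxy)-2-[3,4-bis(benzyloxy)-5-hydroxyphenyl]-7-(triisopropylsilyloxy)-4H-chromen-4-one | O=c1cc(-c3cc(O)c(OCc4ccccc4)c(OCc4ccccc4)c3)oc2cc(O[Si](C(C)C)(C(C)C)C(C)C)cc(OCc3ccccc3)c12 | intermediate
19 | 5-(benzyloxy)-2-[3,4-bis(benzyloxy)-5-hydroxyphenyl]-7-hydroxy-4H-chromen-4-one | O=c1cc(-c3cc(O)c(OCc4ccccc4)c(OCc4ccccc4)c3)oc2cc(O)cc(OCc3ccccc3)c12 | intermediate
20 | 5-(benzyloxy)-2-[3,4-bis(benzyloxy)-5-(sulfooxy)phenyl]-4-oxo-4H-chromen-7-yl hydrogen sulfate | O=c1cc(-c3cc(OS(=O)(=O)O)c(OCc4ccccc4)c(OCc4ccccc4)c3)oc2cc(OS(=O)(=O)O)cc(OCc3ccccc3)c12 | intermediate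
21 | tricetin 7,3'-disulfate | O=c1cc(-c2cc(O)c(O)c(OS(=O)(=O)O)c2)oc2cc(OS(=O)(=O)O)cc(O)c12 | target

Total step count: 12 steps (3 to the chlorocyclobutenone, 5 to the stannane, the coupling, 3 to the target).
Longest linear sequence: 9 steps (steps 4 to 12, from 2,4,6-trihydroxyacetophenone).

Steps most likely to fail

1. Step 9. Chloride 6 is a vinylogous α-chloro ether and may ionise and lose a benzyl group before oxidative addition. Transfer of the hindered, electron-poor 1-substituted alkenyl group from tin may be slow enough for protodestannylation to win. Bond formation at C2 would give the wrong substitution pattern in ring B. The fallback abandons the ring construction and takes ring B ready-made from gallic acid; it sets out from 9 and returns to the route at 19. Commercial methyl gallate would be benzylated at O-3 and O-4 (BnBr, K2CO3, DMF, separation from the mono- and tribenzyl ethers) to methyl 3,4-bis(benzyloxy)-5-hydroxybenzoate F1. Silylation (TIPSCl, imidazole, DMF) would give methyl 3,4-bis(benzyloxy)-5-(triisopropylsilyloxy)benzoate F2. The lithium dianion of 9 (LiN(SiMe3)2, THF, −78 °C → rt) would be C-acylated by F2 to 1-[2-(benzyloxy)-6-hydroxy-4-(triisopropylsilyloxy)phenyl]-3-[3,4-bis(benzyloxy)-5-(triisopropylsilyloxy)phenyl]propane-1,3-dione F3. Cyclodehydration with p-TsOH in toluene at 80 °C (Baker–Venkataraman-type flavone synthesis) would give 5-(benzyloxy)-2-[3,4-bis(benzyloxy)-5-(triisopropylsilyloxy)phenyl]-7-(triisopropylsilyloxy)-4H-chromen-4-one F4. Bu4NF/AcOH in THF would remove both silyl groups and give 19.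

2. Step 3. The mesylate and the chloride may both ionise, after which chloride attacks a benzyl group and the ring collapses to a cyclobutenedione; the chloride may also not survive the wash. The fallback never isolates a chloride; it sets out from 4 and returns at 18. Alcohol 4 would be acetylated under non-ionising conditions (Ac2O, pyridine, catalytic DMAP, CH2Cl2, 0 °C) to 2,3-bis(benzyloxy)-4-oxocyclobut-2-en-1-yl acetate F5 (racemic), a stable allylic ester. F5 would be coupled with stannane 14 under the conditions of allylic acetate–stannane coupling (Pd2(dba)3, tri(2-furyl)phosphine, LiCl, DMF, 40 °C), in which zerovalent palladium opens the allylic C–O bond and chloride enters only on the metal, to give the coupled cyclobutenone 15. Heating to 100 °C would then carry 15 through the same ring expansion to 18.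

3. Step 6. C-Acylation by the hindered ketal ester may stay incomplete, and the acid stage may either leave the α-keto ketal unhydrolysed or begin to remove the aryl silyl ether. The fallback reaches the ketone through the chromone-2-carboxylate; it sets out from 9 and returns at 12. The dianion of 9 (LiN(SiMe3)2, THF, −78 → 0 °C) would be acylated with diethyl oxalate to ethyl 4-[2-(benzyloxy)-6-hydroxy-4-(triisopropylsilyloxy)phenyl]-2,4-dioxobutanoate F6. p-TsOH in toluene at 80 °C would close the pyranone to ethyl 5-(benzyloxy)-4-oxo-7-(triisopropylsilyloxy)-4H-chromene-2-carboxylate F7. Me(MeO)NH·HCl and iPrMgCl (THF, −20 °C) would convert the ester into 5-(benzyloxy)-N-methoxy-N-methyl-4-oxo-7-(triisopropylsilyloxy)-4H-chromene-2-carboxamide F8. MeMgBr (THF, −78 °C) would add once to this Weinreb amide and give 12.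

Further compounds
F1 | step 9 | methyl 3,4-bis(benzyloxy)-5-hydroxybenzoate | COC(=O)c1cc(O)c(OCc2ccccc2)c(OCc2ccccc2)c1
F2 | step 9 | methyl 3,4-bis(benzyloxy)-5-(triisopropylsilyloxy)benzoate | COC(=O)c1cc(O[Si](C(C)C)(C(C)C)C(C)C)c(OCc2ccccc2)c(OCc2ccccc2)c1
F3 | step 9 | 1-[2-(benzyloxy)-6-hydroxy-4-(triisopropylsilyloxy)phenyl]-3-[3,4-bis(benzyloxy)-5-(triisopropylsilyloxy)phenyl]propane-1,3-dione | O=C(CC(=O)c1cc(O[Si](C(C)C)(C(C)C)C(C)C)c(OCc2ccccc2)c(OCc2ccccc2)c1)c1c(O)cc(O[Si](C(C)C)(C(C)C)C(C)C)cc1OCc1ccccc1
F4 | step 9 | 5-(benzyloxy)-2-[3,4-bis(benzyloxy)-5-(triisopropylsilyloxy)phenyl]-7-(triisopropylsilyloxy)-4H-chromen-4-one | O=c1cc(-c3cc(O[Si](C(C)C)(C(C)C)C(C)C)c(OCc4ccccc4)c(OCc4ccccc4)c3)oc2cc(O[Si](C(C)C)(C(C)C)C(C)C)cc(OCc3ccccc3)c12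
F5 | step 3 | 2,3-bis(benzyloxy)-4-oxocyclobut-2-en-1-yl acetate (racemic) | CC(=O)OC1C(=O)C(OCc2ccccc2)=C1OCc1ccccc1
F6 | step 6 | ethyl 4-[2-(benzyloxy)-6-hydroxy-4-(triisopropylsilyloxy)phenyl]-2,4-dioxobutanoate | CCOC(=O)C(=O)CC(=O)c1c(O)cc(O[Si](C(C)C)(C(C)C)C(C)C)cc1OCc1ccccc1
F7 | step 6 | ethyl 5-(benzyloxy)-4-oxo-7-(triisopropylsilyloxy)-4H-chromene-2-carboxylate | CCOC(=O)c1cc(=O)c2c(OCc3ccccc3)cc(O[Si](C(C)C)(C(C)C)C(C)C)cc2o1
F8 | step 6 | 5-(benzyloxy)-N-methoxy-N-methyl-4-oxo-7-(triisopropylsilyloxy)-4H-chromene-2-carboxamide | CON(C)C(=O)c1cc(=O)c2c(OCc3ccccc3)cc(O[Si](C(C)C)(C(C)C)C(C)C)cc2o1
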